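The data stem from a simulated flask for substances that don't exist; the scatter is artificial.

At 12 min the reading in each flask can be held against one number taken from the charge. Take [nucleophile] at the start less [protic impurity] at the start, halve it, and divide by [electrophile] at the start. This two-for-one share gives 47.5% for east, 62.5% for south and 82.5% for south-east. It counts one nucleophile lost per protic impurity, then two per product: one reacts, one binds the acid set free. On this count nucleophile is the limiting reagent, even in south-east.

| flask | electrophile | nucleophile | protic impurity | remark | time |
|---|---|---|---|---|---|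
| beta | 20 mM | 16 mM | 1 mM | run made earlier |  |
| epsilon | 20 mM | 24 mM | 1 mM | run made earlier |  |
| theta | 20 mM | 27 mM | 1 mM | run made earlier |  |
| east | 20 mM | 20.0 mM | 1.00 mM |  | 12 min |
| south | 20 mM | 26.0 mM | 1.00 mM |  | 12 min |
| south-east | 20 mM | 34.0 mM | 1.00 mM |  | 12 min |

| run | time / min | electrophile / % | product / % |
|---|---|---|---|
| beta | 0.500 | 93.9 | 6.1 |
| beta | 1.50 | 86.5 | 14.8 |
| beta | 3.00 | 76.3 | 20.0 |
| beta | 4.00 | 75.1 | 24.6 |
| beta | 6.00 | 72.3 | 30.4 |
| epsilon | 1.33 | 79.3 | 18.6 |
| epsilon | 2.50 | 72.3 | 26.9 |
| epsilon | 4.00 | 64.9 | 36.3 |
| epsilon | 5.00 | 61.7 | 39.1 |
| epsilon | 6.00 | 59.7 | 41.4 |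
| theta | 0.500 | 90.1 | 8.3 |
| theta | 1.50 | 75.8 | 24.6 |
| theta | 3.00 | 65.0 | 33.8 |
| theta | 4.00 | 61.2 | 40.9 |
| theta | 6.00 | 53.7 | 47.4 |

(readings scatter by 1 percentage point)

1. part of the electrophile that has reacted at the end, east
2. part of the electrophile that has reacted at the end, south
3. part of the electrophile that has reacted at the end, south-east
4. what raising the concentration of nucleophile from its lowest to its highest value here does to the part of the electrophile that has reacted (changes below 5 percentage points count as none) (it rises / no change / it falls)

- what may be going on: electrophile + nucleophile -> acid set free + product; nucleophile + acid set free <-> protonated nucleophile; nucleophile <-> dormant form; nucleophile + protic impurity -> quenched reagent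

The earlier runs carry the share. At the last reading, 6.00 min, the reacted part read from the electrophile is 27.7% in beta, 40.3% in epsilon and 46.3% in theta. Those readings are 0.739, 0.701 and 0.712 of their shares, close together across charges from 16 mM to 27 mM. The hunch that more nucleophile carries the electrophile further fits this. The reckoning here stops at the shares, which are marks and not readings for 12 min. The forecast goes on to 44%, 56% and 70%, and its answer on the trend is: it rises. Its ground is that “each product frees an acid, which ties up a second nucleophile”.

    electrophile + nucleophile → acid set free + product (k = 0.163 /M/s)
    nucleophile + acid set free ⇌ protonated nucleophile, settled at all times (K = 4.80 × 10⁵ /M)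
    nucleophile ⇌ dormant form (K = 0.357, k = 0.00357 /s)
    nucleophile + protic impurity → quenched reagent (k = 2.88 /M/s)

The flasks give 42.7%, 54.4% and 67.9%, and the answer on the trend is: it rises, by 25 percentage points, so the forecast stands within its tolerance. South-east holds 0.823 of its share at 12 min and reads 83.3% at 120 min, against a share of 82.5%. In south-east half of the quenching turnover is done by 0.124 min, while the electrophile's half-life by its step with nucleophile is 4.9 min at 1.98 min, far longer. By 1.20 min the quenching step in south-east has 99.4% of its turnover up to 12 min behind it, and 0% of the protic impurity stands unbound at 12.0 min. A flask like south-east but with 34 mM of electrophile has a share of 48.5%, and at 12 min it stands at 46.9%.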